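The target is a cis-fused tetrahydrofuran–γ-lactone whose ring-fusion bond C8'–C8 (C8' alpha to the lactone carbonyl, C8 bearing the OCH2 carbon C9) lies next to the benzylic lactone bond C7–O. Both are made at once: a malonyl radical at C8', generated oxidatively, closes the tetrahydrofuran ring onto a cinnamyl ether, and the oxidised benzylic centre C7 is captured by the cis ester to close the lactone ring, the C7' stereocentre (catechol-bearing O–CH) steering C8, C8' and C7. The precursor is an enantiopure dibenzyl (aryl)(cinnamyloxy)methylmalonate with all phenols as benzyl ethers, so that one hydrogenolysis–decarboxylation finishes the synthesis.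

Key step: step 7

Remark: lignan locants are used (C7 and C7' are the O–CH carbons bearing the guaiacyl and catechol rings, C9' is the lactone carbonyl); compounds 1, 2 and 11 are taken as purchasable.

Step 1
Reactants: 1 3,4-bis(benzyloxy)benzoic acid; 2 3-(benzyloxy)-3-oxopropanoic acid (mono-benzyl malonate)
Product: 5 benzyl 3-[3,4-bis(benzyloxy)phenyl]-3-oxopropanoate, via acyl imidazolide 3 (not isolated), via aroylmalonic half ester 4 (not isolated)
Conditions: 1, CDI, THF, rt; then 2, MgCl2, Et3N, MeCN, rt to 40 °C; aq. HCl work-up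
Reagents that add atoms: none
Why: Masamune–Brooks-type decarboxylative Claisen condensation, in which the magnesium enolate of the malonic half ester is C-acylated by the acyl imidazolide and loses CO2 on acidification, a standard entry to aryl β-keto esters that leaves benzyl ethers untouched.

Step 2
Reactants: 5 benzyl 3-[3,4-bis(benzyloxy)phenyl]-3-oxopropanoate
Product: 6 benzyl (3S)-3-[3,4-bis(benzyloxy)phenyl]-3-hydroxypropanoate
Conditions: RuCl[(S,S)-TsDPEN](p-cymene) (1 mol%), HCO2H/Et3N (5:2), DMF, 40 °C
Reagents that add atoms: none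
Why: Noyori-type asymmetric transfer hydrogenation of an aryl β-keto ester, in which the (S,S)-diamine ligand should, by the sense of induction established for aryl ketones, deliver hydride to the face that gives the S carbinol (the future C7'), while benzyl ethers and the benzyl ester are inert to the formate reductant.

Step 3
Reactants: 6 benzyl (3S)-3-[3,4-bis(benzyloxy)phenyl]-3-hydroxypropanoate
Product: 7 benzyl (3S)-3-[3,4-bis(benzyloxy)phenyl]-3-(prop-2-en-1-yloxy)propanoate
Conditions: allyl bromide (6 equiv), Ag2O (2 equiv), 4 Å MS, Et2O, rt to 35 °C, dark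
Reagents that add atoms: allyl bromide, C=CCBr
Why: Ag2O-mediated Williamson etherification alkylates the secondary carbinol under essentially neutral conditions, so the β-hydroxy ester should neither dehydrate nor undergo retro-aldol cleavage, and C7' keeps its configuration because no bond to it is broken.

Step 4
Reactants: 7 benzyl (3S)-3-[3,4-bis(benzyloxy)phenyl]-3-(prop-2-en-1-yloxy)propanoate
Product: 10 dibenzyl 2-{(S)-[3,4-bis(benzyloxy)phenyl](prop-2-en-1-yloxy)methyl}propanedioate, via lithium ester enolate 8 (not isolated), via lithium malonate enolate 9 (not isolated)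
Conditions: LiN(iPr)2 (2.1 equiv), THF, −78 °C; BnOCOCl (1.05 equiv), −78 °C; AcOH quench at −78 °C
Reagents that add atoms: benzyl chloroformate, O=C(Cl)OCc1ccccc1
Why: Crossed Claisen-type C-acylation of an ester enolate by a chloroformate, with a second equivalent of base storing the more acidic malonate as its enolate; holding the mixture at −78 °C until the acidic quench should suppress β-elimination of the allyloxy group and any reversible alkoxide loss that would erode C7', and building the malonate only after the ether excludes competing C-alkylation.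

Step 5
Reactants: 11 4-(benzyloxy)-3-methoxybenzaldehyde
Product: 12 1-(benzyloxy)-4-ethenyl-2-methoxybenzene
Conditions: Ph3PCH3Br, KOtBu, THF, 0 °C to rt
Reagents that add atoms: methyltriphenylphosphonium bromide, C[P+](c1ccccc1)(c1ccccc1)c1ccccc1.[Br-]
Why: Wittig methylenation of a non-enolisable aromatic aldehyde, to which the benzyl ether is inert.

Step 6
Reactants: 10 dibenzyl 2-{(S)-[3,4-bis(benzyloxy)phenyl](prop-2-en-1-yloxy)methyl}propanedioate; 12 1-(benzyloxy)-4-ethenyl-2-methoxybenzene (3 equiv)
Product: 13 dibenzyl 2-{(S)-[3,4-bis(benzyloxy)phenyl]{[(2E)-3-[4-(benzyloxy)-3-methoxyphenyl]prop-2-en-1-yl]oxy}methyl}propanedioate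
Conditions: second-generation Grubbs catalyst (5 mol%), CH2Cl2, 40 °C
Reagents that add atoms: none
Why: Olefin cross-metathesis of a terminal allyl ether with an excess of an electron-rich styrene should give the (E)-cinnamyl ether under thermodynamic control with loss of ethylene, and it avoids an ionisation-prone para-alkoxycinnamyl halide while leaving the malonate C–H, the esters and C7' untouched.

Step 7
Reactants: 13 dibenzyl 2-{(S)-[3,4-bis(benzyloxy)phenyl]{[(2E)-3-[4-(benzyloxy)-3-methoxyphenyl]prop-2-en-1-yl]oxy}methyl}propanedioate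
Product: 14 benzyl (1S,4S,5R,8R)-8-[3,4-bis(benzyloxy)phenyl]-4-[4-(benzyloxy)-3-methoxyphenyl]-2-oxo-3,7-dioxabicyclo[3.3.0]octane-1-carboxylate
Conditions: Mn(OAc)3·2H2O (2.2 equiv), Cu(OAc)2·H2O (0.2 equiv), KOAc (2 equiv), degassed AcOH, 70 °C
Reagents that add atoms: none
Why: Mn(OAc)3 (trivalent manganese) enolises the malonate, the only acidic C–H, and oxidises it to an electrophilic C8' radical that adds to C8 of the electron-rich styrene by 5-exo-trig closure (tetrahydrofuran ring, bond C8'–C8), giving a benzylic C7 radical where the 6-endo path would give a non-stabilised one. Divalent copper, regenerated by trivalent manganese, oxidises this radical to a cation stabilised by the para-benzyloxy group, and the carbonyl oxygen of the ester lying cis to the C7 arm captures it in a five-membered 5-exo-trig closure (γ-lactone ring, bond C7–O), the benzyl group of the lactonium ion passing to acetate as benzyl acetate. The closest known reaction type is the Mn(OAc)3/Cu(OAc)2 oxidative free-radical cyclisation of unsaturated malonates with lactonisation at the oxidised benzylic terminus. C8 is set by C7' through a chair-like transition state in which the C7' aryl group lies pseudo-equatorial, where it should avoid eclipsing an ester of the planar radical, and so ends trans to the C7 arm; C8' becomes stereogenic only on lactonisation and is held cis-fused by the bicyclo[3.3.0] geometry; C7 should close with its aryl group on the convex face, the arrangement also favoured if the benzylic C–O bond ionises reversibly. The step needs chemoselective oxidation, 5-exo regioselectivity and diastereocontrol from one stereocentre: the product has no α-hydrogen and cannot be oxidised again, benzyl ethers are inert where free phenols would not be, and two identical benzyl esters make it irrelevant which one lactonises while giving up their alkyl group more readily than methyl esters would.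

Step 8
Reactants: 14 benzyl (1S,4S,5R,8R)-8-[3,4-bis(benzyloxy)phenyl]-4-[4-(benzyloxy)-3-methoxyphenyl]-2-oxo-3,7-dioxabicyclo[3.3.0]octane-1-carboxylate
Product: 16 (1S,4S,5R,8S)-8-(3,4-dihydroxyphenyl)-4-(4-hydroxy-3-methoxyphenyl)-3,7-dioxabicyclo[3.3.0]octan-2-one, via lactone carboxylic acid 15 (not isolated)
Conditions: H2 (1 atm), 10% Pd/C, EtOAc, rt; filter under argon; 1,4-dioxane, 95 °C
Reagents that add atoms: none
Why: Catalytic hydrogenolysis in a neutral aprotic solvent should remove the four O-benzyl groups (three aryl ethers, one ester) faster than it touches the ring benzylic C–O bonds, and the freed α-carboxy lactone decarboxylates thermally through its enol, which can be protonated at C8' only from the convex face, giving the cis-fused lactone with H8' cis to H8.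

Compound list
1 | 3,4-bis(benzyloxy)benzoic acid | O=C(O)c1ccc(OCc2ccccc2)c(OCc2ccccc2)c1 | starting material
2 | 3-(benzyloxy)-3-oxopropanoic acid (mono-benzyl malonate) | O=C(O)CC(=O)OCc1ccccc1 | starting material
3 | [3,4-bis(benzyloxy)phenyl](1H-imidazol-1-yl)methanone | O=C(c1ccc(OCc2ccccc2)c(OCc2ccccc2)c1)n1ccnc1 | intermediate (not isolated)
4 | 2-[3,4-bis(benzyloxy)benzoyl]-3-(benzyloxy)-3-oxopropanoic acid (present as its magnesium chelate) | O=C(O)C(C(=O)OCc1ccccc1)C(=O)c1ccc(OCc2ccccc2)c(OCc2ccccc2)c1 | intermediate (not isolated)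
5 | benzyl 3-[3,4-bis(benzyloxy)phenyl]-3-oxopropanoate | O=C(CC(=O)OCc1ccccc1)c1ccc(OCc2ccccc2)c(OCc2ccccc2)c1 | intermediate
6 | benzyl (3S)-3-[3,4-bis(benzyloxy)phenyl]-3-hydroxypropanoate | O[C@@H](CC(=O)OCc1ccccc1)c1ccc(OCc2ccccc2)c(OCc2ccccc2)c1 | intermediate
7 | benzyl (3S)-3-[3,4-bis(benzyloxy)phenyl]-3-(prop-2-en-1-yloxy)propanoate | C=CCO[C@@H](CC(=O)OCc1ccccc1)c1ccc(OCc2ccccc2)c(OCc2ccccc2)c1 | intermediate
8 | lithium enolate of 7 (same spatial arrangement at C7') | [Li+].C=CCO[C@@H](C=C([O-])OCc1ccccc1)c1ccc(OCc2ccccc2)c(OCc2ccccc2)c1 | intermediate (not isolated)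
9 | lithium enolate of 10 (same spatial arrangement at C7') | [Li+].C=CCO[C@@H](C(C(=O)OCc1ccccc1)=C([O-])OCc1ccccc1)c1ccc(OCc2ccccc2)c(OCc2ccccc2)c1 | intermediate (not isolated)
10 | dibenzyl 2-{(S)-[3,4-bis(benzyloxy)phenyl](prop-2-en-1-yloxy)methyl}propanedioate | C=CCO[C@@H](C(C(=O)OCc1ccccc1)C(=O)OCc1ccccc1)c1ccc(OCc2ccccc2)c(OCc2ccccc2)c1 | intermediate
11 | 4-(benzyloxy)-3-methoxybenzaldehyde | COc1cc(C=O)ccc1OCc1ccccc1 | starting material
12 | 1-(benzyloxy)-4-ethenyl-2-methoxybenzene | COc1cc(C=C)ccc1OCc1ccccc1 | intermediate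
13 | dibenzyl 2-{(S)-[3,4-bis(benzyloxy)phenyl]{[(2E)-3-[4-(benzyloxy)-3-methoxyphenyl]prop-2-en-1-yl]oxy}methyl}propanedioate | COc1cc(/C=C/CO[C@@H](C(C(=O)OCc2ccccc2)C(=O)OCc2ccccc2)c2ccc(OCc3ccccc3)c(OCc3ccccc3)c2)ccc1OCc1ccccc1 | intermediate
14 | benzyl (1S,4S,5R,8R)-8-[3,4-bis(benzyloxy)phenyl]-4-[4-(benzyloxy)-3-methoxyphenyl]-2-oxo-3,7-dioxabicyclo[3.3.0]octane-1-carboxylate (cis-fused; both aryl groups on the convex face) | COc1cc([C@H]2OC(=O)[C@@]3(C(=O)OCc4ccccc4)[C@@H]2CO[C@@H]3c2ccc(OCc3ccccc3)c(OCc3ccccc3)c2)ccc1OCc1ccccc1 | intermediate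
15 | (1S,4S,5R,8R)-8-(3,4-dihydroxyphenyl)-4-(4-hydroxy-3-methoxyphenyl)-2-oxo-3,7-dioxabicyclo[3.3.0]octane-1-carboxylic acid | COc1cc([C@H]2OC(=O)[C@@]3(C(=O)O)[C@@H]2CO[C@@H]3c2ccc(O)c(O)c2)ccc1O | intermediate (not isolated)
16 | (1S,4S,5R,8S)-8-(3,4-dihydroxyphenyl)-4-(4-hydroxy-3-methoxyphenyl)-3,7-dioxabicyclo[3.3.0]octan-2-one | COc1cc([C@H]2OC(=O)[C@H]3[C@@H]2CO[C@@H]3c2ccc(O)c(O)c2)ccc1O | target

Total step count: 8. Longest linear sequence: 7 steps (steps 1, 2, 3, 4, 6, 7, 8 from compound 1); step 5 is a one-step branch.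

Steps most likely to fail

Step 7. The hindered malonate may enolise slowly, which would let acetolysis of the electron-rich cinnamyl ether or β-elimination of the allylic alkoxide compete. The C7 cation may also be diverted by acetate or lose a proton, and facial control in the 5-exo closure may be incomplete. The fallback splits the cascade into an atom-transfer sequence under non-oxidative, non-acidic conditions and sets out from 13. Deprotonation (NaH, THF, 0 °C) and iodination with N-iodosuccinimide should give the α-iodomalonate dibenzyl 2-{(R)-[3,4-bis(benzyloxy)phenyl]{[(2E)-3-[4-(benzyloxy)-3-methoxyphenyl]prop-2-en-1-yl]oxy}methyl}-2-iodopropanedioate F1 (same spatial arrangement at C7' as 13). Iodine atom-transfer radical cyclisation (Et3B, trace air, benzene, rt) should close the tetrahydrofuran ring and leave the benzylic iodide dibenzyl (2R,4R)-2-[3,4-bis(benzyloxy)phenyl]-4-{[4-(benzyloxy)-3-methoxyphenyl](iodo)methyl}oxolane-3,3-dicarboxylate F2. On warming in toluene this iodide ionises at C7 and lactonises through the cis ester with loss of benzyl iodide, which returns the route to 14.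

Step 8. Hydrogenolysis may go on to cleave the benzylic lactone bond C7–O, which in the free acid is activated as a malonic-type leaving group, or the free-phenol acid may ionise at C7 while it is heated. The fallback sets out from 14 and decarboxylates before any phenol is freed. Krapcho dealkoxycarbonylation (LiCl, wet DMSO, 120 °C; chloride removes the ester benzyl group by SN2, the carboxylate loses CO2, protonation gives the cis fusion) should give (1S,4S,5R,8S)-8-[3,4-bis(benzyloxy)phenyl]-4-[4-(benzyloxy)-3-methoxyphenyl]-3,7-dioxabicyclo[3.3.0]octan-2-one F3. Catalytic transfer hydrogenolysis (Pd/C, 1,4-cyclohexadiene, EtOAc–EtOH, rt) then has only three aryl benzyl ethers to remove on a neutral lactone and returns the route to 16.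

Step 4. The ester enolate may expel the β-allyloxy group (E1cB) before it is acylated, or configuration at C7' may be lost by reversible alkoxide expulsion from the malonate enolate if the mixture warms. The fallback reverses the order of the two operations and sets out from 6. The alkoxide–enolate dianion (LiN(iPr)2, 2.1 equiv, THF, −78 °C), whose β-oxido group cannot leave, is C-acylated with benzyl chloroformate to give dibenzyl 2-{(S)-[3,4-bis(benzyloxy)phenyl](hydroxy)methyl}propanedioate F4. Acid-catalysed O-allylation with allyl 2,2,2-trichloroacetimidate (TfOH cat., CH2Cl2–cyclohexane, 0 °C), under which the malonate carbon is not nucleophilic, returns the route to 10.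

Further compounds
F1 | step 7 | dibenzyl 2-{(R)-[3,4-bis(benzyloxy)phenyl]{[(2E)-3-[4-(benzyloxy)-3-methoxyphenyl]prop-2-en-1-yl]oxy}methyl}-2-iodopropanedioate | COc1cc(/C=C/CO[C@@H](C(I)(C(=O)OCc2ccccc2)C(=O)OCc2ccccc2)c2ccc(OCc3ccccc3)c(OCc3ccccc3)c2)ccc1OCc1ccccc1
F2 | step 7 | dibenzyl (2R,4R)-2-[3,4-bis(benzyloxy)phenyl]-4-{[4-(benzyloxy)-3-methoxyphenyl](iodo)methyl}oxolane-3,3-dicarboxylate (epimers at the iodinated carbon) | COc1cc(C(I)[C@H]2CO[C@H](c3ccc(OCc4ccccc4)c(OCc4ccccc4)c3)C2(C(=O)OCc2ccccc2)C(=O)OCc2ccccc2)ccc1OCc1ccccc1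
F3 | step 8 | (1S,4S,5R,8S)-8-[3,4-bis(benzyloxy)phenyl]-4-[4-(benzyloxy)-3-methoxyphenyl]-3,7-dioxabicyclo[3.3.0]octan-2-one | COc1cc([C@H]2OC(=O)[C@H]3[C@@H]2CO[C@@H]3c2ccc(OCc3ccccc3)c(OCc3ccccc3)c2)ccc1OCc1ccccc1
F4 | step 4 | dibenzyl 2-{(S)-[3,4-bis(benzyloxy)phenyl](hydroxy)methyl}propanedioate | O[C@@H](C(C(=O)OCc1ccccc1)C(=O)OCc1ccccc1)c1ccc(OCc2ccccc2)c(OCc2ccccc2)c1
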